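**Retrosynthetic overview**

1. Ferutinine 20 ⇒ jaeschkeanadiol 17 + 4-acetoxybenzoyl chloride 18; diol 17 ⇐ ketol 16 by hydroxyl-directed reduction (sets C4).
2. Ketol 16 ⇐ syn-epoxy alcohol 13 by a stereospecific 1,2-hydride shift (sets C3a and C3); 13 ⇐ enone 11 by CBS reduction and directed epoxidation.
3. Enone 11 ⇐ open-chain 5,10-dioxofarnesane allylsilane 8 in one flask: C1–C7 closure first (seven-membered ring, quaternary centre), then C6–C10 closure (five-membered ring).
4. 8 ⇐ geranic acid 3 + but-2-yn-1-ol 1, via ester 4, methylenation/Claisen rearrangement (tertiary allylsilane) and epoxide-to-ketone rearrangement of the distal olefin.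

Assumption: the presumed biosynthesis is the daucane sequence from farnesyl diphosphate (C1–C7 closure, then C6–C10 closure, hydration at C10, late oxygenation and acylation at C5); open-chain compounds carry farnesane numbering and bicyclic ones azulene numbering (C7 = C8a, C6 = C3a, C10 = C3, C5 = C4); in step 6 the catalyst enantiomer that furnishes the 8aR enone is the one used.

**Route**

Step 1
Reactants: 1 but-2-yn-1-ol
Product: 2 (2Z)-3-(triethylsilyl)but-2-en-1-ol
Conditions: Et3SiH, [Ru(C5Me5)(MeCN)3]PF6 (1 mol %), CH2Cl2, 0 °C to rt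
Reagents that add atoms: triethylsilane, CC[SiH](CC)CC
Why: Trost trans-hydrosilylation of a propargylic alcohol puts silicon on the alkyne carbon distal to the hydroxyl; the olefin geometry is of no later consequence.

Step 2
Reactants: 2 (2Z)-3-(triethylsilyl)but-2-en-1-ol, 3 geranic acid [(2E)-3,7-dimethylocta-2,6-dienoic acid]
Product: 4 (2Z)-3-(triethylsilyl)but-2-en-1-yl (2E)-3,7-dimethylocta-2,6-dienoate
Conditions: EDC·HCl, 4-(dimethylamino)pyridine (10 mol %), CH2Cl2, 0 °C to rt
Reagents that add atoms: none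
Why: Carbodiimide (Steglich-type) esterification of a primary allylic alcohol; low temperature and catalytic 4-(dimethylamino)pyridine keep the 2E-enoate from deconjugating.

Step 3
Reactants: 4 (2Z)-3-(triethylsilyl)but-2-en-1-yl (2E)-3,7-dimethylocta-2,6-dienoate
Product: 6 (6E)-3,7,11-trimethyl-3-(triethylsilyl)dodeca-1,6,10-trien-5-one, via allyl vinyl ether 5 (not isolated)
Conditions: Ti(C5H5)2(CH3)2, toluene, 70 °C (dark), then 110 °C
Reagents that add atoms: dimethyltitanocene, C[Ti](C)(C1C=CC=C1)C1C=CC=C1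
Why: Petasis methylenation of the ester carbonyl gives the allyl vinyl ether, whose Claisen [3,3] rearrangement joins C4 to the silicon-bearing C3 and releases the terminal vinyl group, giving the tertiary allylsilane (C3 racemic, destroyed in step 6).

Step 4
Reactants: 6 (6E)-3,7,11-trimethyl-3-(triethylsilyl)dodeca-1,6,10-trien-5-one
Product: 7 (6E)-10,11-epoxy-3,7,11-trimethyl-3-(triethylsilyl)dodeca-1,6-dien-5-one
Conditions: mCPBA (1.05 equiv), NaHCO3, CH2Cl2, −20 to 0 °C
Reagents that add atoms: 3-chloroperbenzoic acid, OOC(=O)c1cccc(Cl)c1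
Why: Prilezhaev epoxidation is fastest at the electron-rich trisubstituted C10=C11 olefin (the enone olefin is deactivated, the monosubstituted vinyl is much slower), bicarbonate prevents protodesilylation, and the epoxide configuration is irrelevant.

Step 5
Reactants: 7 (6E)-10,11-epoxy-3,7,11-trimethyl-3-(triethylsilyl)dodeca-1,6-dien-5-one
Product: 8 (6E)-3,7,11-trimethyl-3-(triethylsilyl)dodeca-1,6-diene-5,10-dione
Conditions: LiClO4 (5 M in Et2O), rt
Reagents that add atoms: none
Why: Meinwald rearrangement: ionisation at the tertiary epoxide carbon C11 and a 1,2-hydride shift from C10 give the isopropyl ketone under neutral lithium-ion catalysis that should spare the allylsilane and enone.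

Step 6
Reactants: 8 (6E)-3,7,11-trimethyl-3-(triethylsilyl)dodeca-1,6-diene-5,10-dione
Product: 11 (8aR)-6,8a-dimethyl-3-(propan-2-yl)-1,2,8,8a-tetrahydroazulen-4(5H)-one, via silyl dienol ether 9 (not isolated), via ketol 10 (not isolated)
Conditions: tetrahydro-1-(2-methylphenyl)-3,3-diphenyl-1H,3H-pyrrolo[1,2-c][1,3,2]oxazaborole·HN(SO2CF3)2 (20 mol %, of the handedness that delivers the drawn configuration), CH2Cl2, −78 to −40 °C; then TiCl4 (1.2 equiv), −78 to 0 °C
Reagents that add atoms: none
Why: Proposed new method: the oxazaborolidinium ion binds the s-trans enone carbonyl and generates an oxygen-stabilised C7 cation in a chiral pocket, C1 of the allylsilane attacks C7 (7-endo intramolecular Hosomi–Sakurai conjugate allylation) to set the quaternary centre as 8aR, and Et3Si+ passes to the enolate oxygen to turn the catalyst over; TiCl4 then drives the Mukaiyama aldol of the regiodefined enol silane 9 onto the C10 ketone (five-membered ring) and dehydration of the tertiary titanium aldolate 10 to the conjugated enone, without an equilibrating base that could move the C6=C7 ring olefin into conjugation; the closest known reaction types are Lewis-acid intramolecular allylsilane additions to enones and dienones that give seven-membered rings, oxazaborolidinium-catalysed enantioselective Mukaiyama–Michael additions, and TiCl4 Mukaiyama aldol condensations with ketones; the catalyst must override 1,5-induction from the racemic C3, and any 8aS material is removed as a diastereomer in step 7.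

Step 7
Reactants: 11 (8aR)-6,8a-dimethyl-3-(propan-2-yl)-1,2,8,8a-tetrahydroazulen-4(5H)-one
Product: 12 (4R,8aR)-6,8a-dimethyl-3-(propan-2-yl)-1,2,4,5,8,8a-hexahydroazulen-4-ol
Conditions: (S)-tetrahydro-1-methyl-3,3-diphenyl-1H,3H-pyrrolo[1,2-c][1,3,2]oxazaborole (20 mol %), catecholborane, toluene, −78 °C
Reagents that add atoms: none
Why: Corey–Bakshi–Shibata reduction with the α-substituted alkenyl side as the large group delivers hydride anti to the angular methyl, giving the 4R carbinol (OH cis to the methyl); the alcohol from any 8aS enone is a separable diastereomer, so this step also secures enantiopurity.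

Step 8
Reactants: 12 (4R,8aR)-6,8a-dimethyl-3-(propan-2-yl)-1,2,4,5,8,8a-hexahydroazulen-4-ol
Product: 13 (3R,3aS,4R,8aR)-3,3a-epoxy-6,8a-dimethyl-3-(propan-2-yl)-1,2,3,3a,4,5,8,8a-octahydroazulen-4-ol
Conditions: VO(acac)2 (5 mol %), tBuOOH, CH2Cl2, 0 °C to rt
Reagents that add atoms: tert-butyl hydroperoxide, CC(C)(C)OO
Why: Hydroxyl-directed vanadium epoxidation delivers oxygen to the C3=C3a olefin on the face of the carbinol oxygen (syn), leaves the isolated C6=C7 olefin alone, and so places the future C3–O bond cis to the angular methyl.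

Step 9
Reactants: 13 (3R,3aS,4R,8aR)-3,3a-epoxy-6,8a-dimethyl-3-(propan-2-yl)-1,2,3,3a,4,5,8,8a-octahydroazulen-4-ol
Product: 16 (3R,3aR,8aR)-3-hydroxy-6,8a-dimethyl-3-(propan-2-yl)-1,2,3,3a,8,8a-hexahydroazulen-4(5H)-one, via epoxy silyl ether 14 (not isolated), via silyloxy ketone 15 (not isolated)
Conditions: TMSOTf (2.2 equiv), iPr2NEt, CH2Cl2, −78 to −40 °C; then aq. citric acid, THF, 0 °C
Reagents that add atoms: none
Why: Semipinacol rearrangement of a syn-2,3-epoxy silyl ether (Jung non-aldol aldol type): the C4 hydride, anti-periplanar to the breaking C3a–O bond, migrates to the face of C3a opposite the oxygen, giving the trans ring fusion and the C4 ketone, while the untouched C3–O bond keeps its configuration.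

Step 10
Reactants: 16 (3R,3aR,8aR)-3-hydroxy-6,8a-dimethyl-3-(propan-2-yl)-1,2,3,3a,8,8a-hexahydroazulen-4(5H)-one
Product: 17 jaeschkeanadiol [(3R,3aS,4S,8aR)-6,8a-dimethyl-3-(propan-2-yl)-1,2,3,3a,4,5,8,8a-octahydroazulene-3,4-diol]
Conditions: Me4NBH(OAc)3, MeCN/AcOH, −30 °C
Reagents that add atoms: none
Why: Evans–Saksena directed reduction: the borohydride bound to the C3 oxygen delivers hydride intramolecularly to the ketone face syn to the C3–O bond, giving the anti-1,3-diol (4S).

Step 11
Reactants: 17 jaeschkeanadiol, 18 4-acetoxybenzoyl chloride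
Product: 20 ferutinine, via acetoxybenzoate 19 (not isolated)
Conditions: pyridine, 4-(dimethylamino)pyridine (10 mol %), CH2Cl2, 0 °C to rt; then pyrrolidine, 0 °C
Reagents that add atoms: none
Why: Acylation takes place only at the secondary C4 hydroxyl (the tertiary C3 hydroxyl is inert), and pyrrolidine aminolysis removes the phenolic acetate far faster than it attacks the hindered alkyl benzoate.

**Compound list**

1 | but-2-yn-1-ol | CC#CCO | starting material
2 | (2Z)-3-(triethylsilyl)but-2-en-1-ol | C/C(=C/CO)[Si](CC)(CC)CC | intermediate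
3 | geranic acid, (2E)-3,7-dimethylocta-2,6-dienoic acid | CC(C)=CCC/C(C)=C/C(=O)O | starting material
4 | (2Z)-3-(triethylsilyl)but-2-en-1-yl (2E)-3,7-dimethylocta-2,6-dienoate | CC(C)=CCC/C(C)=C/C(=O)OC/C=C(/C)[Si](CC)(CC)CC | intermediate
5 | allyl vinyl ether, triethyl[(2Z)-4-{[(3E)-4,8-dimethylnona-1,3,7-trien-2-yl]oxy}but-2-en-2-yl]silane | C=C(OC/C=C(/C)[Si](CC)(CC)CC)/C=C(\C)CCC=C(C)C | intermediate
6 | (6E)-3,7,11-trimethyl-3-(triethylsilyl)dodeca-1,6,10-trien-5-one (racemic at C3) | C=CC(C)([Si](CC)(CC)CC)CC(=O)/C=C(\C)CCC=C(C)C | intermediate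
7 | (6E)-10,11-epoxy-3,7,11-trimethyl-3-(triethylsilyl)dodeca-1,6-dien-5-one (stereoisomer mixture) | C=CC(C)([Si](CC)(CC)CC)CC(=O)/C=C(\C)CCC1OC1(C)C | intermediate
8 | (6E)-3,7,11-trimethyl-3-(triethylsilyl)dodeca-1,6-diene-5,10-dione (racemic at C3) | C=CC(C)([Si](CC)(CC)CC)CC(=O)/C=C(\C)CCC(=O)C(C)C | intermediate
9 | silyl dienol ether, 1-[(1R)-1,5-dimethyl-3-[(triethylsilyl)oxy]cyclohepta-2,5-dien-1-yl]-4-methylpentan-3-one | CC1=CC[C@@](C)(CCC(=O)C(C)C)C=C(O[Si](CC)(CC)CC)C1 | intermediate
10 | ketol, (8aR)-3-hydroxy-6,8a-dimethyl-3-(propan-2-yl)-1,2,3,3a,8,8a-hexahydroazulen-4(5H)-one (C3/C3a diastereomer mixture, as titanium aldolate) | CC1=CC[C@@]2(C)CCC(O)(C(C)C)C2C(=O)C1 | intermediate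
11 | (8aR)-6,8a-dimethyl-3-(propan-2-yl)-1,2,8,8a-tetrahydroazulen-4(5H)-one | CC1=CC[C@@]2(C)CCC(C(C)C)=C2C(=O)C1 | intermediate
12 | (4R,8aR)-6,8a-dimethyl-3-(propan-2-yl)-1,2,4,5,8,8a-hexahydroazulen-4-ol | CC1=CC[C@@]2(C)CCC(C(C)C)=C2[C@H](O)C1 | intermediate
13 | (3R,3aS,4R,8aR)-3,3a-epoxy-6,8a-dimethyl-3-(propan-2-yl)-1,2,3,3a,4,5,8,8a-octahydroazulen-4-ol (epoxide O, OH and angular CH3 on one face) | CC1=CC[C@@]2(C)CC[C@]3(C(C)C)O[C@]23[C@H](O)C1 | intermediate
14 | epoxy silyl ether, trimethylsilyl ether of 13 | CC1=CC[C@@]2(C)CC[C@]3(C(C)C)O[C@]23[C@H](O[Si](C)(C)C)C1 | intermediate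
15 | silyloxy ketone, 3-O-trimethylsilyl ether of 16 | CC1=CC[C@@]2(C)CC[C@@](O[Si](C)(C)C)(C(C)C)[C@@H]2C(=O)C1 | intermediate
16 | (3R,3aR,8aR)-3-hydroxy-6,8a-dimethyl-3-(propan-2-yl)-1,2,3,3a,8,8a-hexahydroazulen-4(5H)-one | CC1=CC[C@@]2(C)CC[C@@](O)(C(C)C)[C@@H]2C(=O)C1 | intermediate
17 | jaeschkeanadiol, (3R,3aS,4S,8aR)-6,8a-dimethyl-3-(propan-2-yl)-1,2,3,3a,4,5,8,8a-octahydroazulene-3,4-diol | CC1=CC[C@@]2(C)CC[C@@](O)(C(C)C)[C@@H]2[C@@H](O)C1 | intermediate
18 | 4-acetoxybenzoyl chloride | CC(=O)Oc1ccc(cc1)C(Cl)=O | starting material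
19 | acetoxybenzoate, jaeschkeanadiol 4-(4-acetoxybenzoate) | CC1=CC[C@@]2(C)CC[C@@](O)(C(C)C)[C@@H]2[C@@H](OC(=O)c2ccc(OC(C)=O)cc2)C1 | intermediate
20 | ferutinine, (3R,3aS,4S,8aR)-3-hydroxy-6,8a-dimethyl-3-(propan-2-yl)-1,2,3,3a,4,5,8,8a-octahydroazulen-4-yl 4-hydroxybenzoate | CC1=CC[C@@]2(C)CC[C@@](O)(C(C)C)[C@@H]2[C@@H](OC(=O)c2ccc(O)cc2)C1 | target

**Step count and risks**

Total steps: 11. Longest linear sequence: 11 (from but-2-yn-1-ol 1; geranic acid 3 enters at step 2 and 4-acetoxybenzoyl chloride 18 at step 11).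

Most likely to fail:

Step 6. The chiral catalyst may be too weak for a β,β-disubstituted enone, or be overridden by the racemic C3. The fallback sets out from 8 and closes both rings with an achiral strong Lewis acid alone (EtAlCl2 or TiCl4, CH2Cl2, −78 to 0 °C), giving the racemic enone F1. The absolute configuration is then introduced by resolution instead of catalysis: the step 7 reagent reduces both enantiomers from the same absolute face, giving 12 and the diastereomeric (4R,8aS)-alcohol F2, which are separated by chromatography. The route is rejoined at 12, with at most half of the material.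

Step 9. The epoxide may open at C3 instead of C3a, or the ring bond C4–C5 may migrate instead of hydride (ring contraction). The fallback sets out from 13: Dess–Martin oxidation gives the epoxy ketone F3, and SmI2 (THF/MeOH, −78 °C) cleaves the C3a–O bond α to the carbonyl, so the regiochemistry is fixed by the ketone. C3a is then set by protonation of the samarium enolate and, if needed, mild equilibration to the trans-fused epimer, which should be favoured because only there can the C3 hydroxyl sit cis to, and hydrogen-bond with, the carbonyl. The route is rejoined at 16.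

Step 5. Alkyl rather than hydride shift, elimination to an allylic alcohol, or premature reaction of the allylsilane are possible. The fallback sets out from 7: H5IO6 (THF/H2O) cleaves the epoxide through its diol to the aldehyde F4; iPrMgCl (THF, −78 °C) adds to the aldehyde in preference to the hindered enone, giving the alcohol F5; Dess–Martin oxidation then gives 8, where the route is rejoined.

**Further compounds**

F1 | step 6 | racemic 6,8a-dimethyl-3-(propan-2-yl)-1,2,8,8a-tetrahydroazulen-4(5H)-one | CC1=CCC2(C)CCC(C(C)C)=C2C(=O)C1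
F2 | step 6 | (4R,8aS)-6,8a-dimethyl-3-(propan-2-yl)-1,2,4,5,8,8a-hexahydroazulen-4-ol | CC1=CC[C@]2(C)CCC(C(C)C)=C2[C@H](O)C1
F3 | step 9 | (3R,3aR,8aR)-3,3a-epoxy-6,8a-dimethyl-3-(propan-2-yl)-1,2,3,3a,8,8a-hexahydroazulen-4(5H)-one | CC1=CC[C@@]2(C)CC[C@]3(C(C)C)O[C@]23C(=O)C1
F4 | step 5 | (4E)-4,8-dimethyl-6-oxo-8-(triethylsilyl)deca-4,9-dienal | C=CC(C)([Si](CC)(CC)CC)CC(=O)/C=C(\C)CCC=O
F5 | step 5 | (6E)-10-hydroxy-3,7,11-trimethyl-3-(triethylsilyl)dodeca-1,6-dien-5-one | C=CC(C)([Si](CC)(CC)CC)CC(=O)/C=C(\C)CCC(O)C(C)C
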